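**Assumptions (one line each)**
- Claisen rearrangement of 3 goes mainly to the less hindered ortho position. The minor regioisomer is removed by chromatography.
- The chiral iodane catalyst enantiomer in Step 4 is chosen empirically to give the (3aS) dienone.

## Retrosynthetic overview
1. Target ⇒ C5 H/OMe stereocentre by 1,4‑reduction of the C4=C5 enone of dienone **9**.
2. **9** ⇒ all‑cis C2/C3 stereocentres by face‑selective reduction of the C2=C3 enol ether of **8**, anti to the quaternary allyl group.
3. **8** ⇒ one step: oxidative dearomative formal [3+2] of 2‑allyl‑4,5‑dimethoxyphenol (**4**) with 1‑(3,4,5‑trimethoxyphenyl)propyne (**7**). This forms the quaternary C3a and the dihydrofuran ring while the arene becomes the cyclohexadienone.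
4. **4** comes from 3,4‑dimethoxyphenol by allylation and Claisen rearrangement. **7** comes from 5‑iodo‑1,2,3‑trimethoxybenzene by Sonogashira coupling with propyne.
5. Ring order: the six‑membered ring is the starting arene. The dihydrofuran forms together with its dearomatization in Step 4.

## Route

**Step 1**
Reactants: **1** 3,4‑dimethoxyphenol; **2** allyl bromide
Product: **3** 1‑(allyloxy)‑3,4‑dimethoxybenzene
Conditions: K2CO3, acetone, reflux
Reagents that add atoms: allyl bromide, C=CCBr
Why: Williamson O‑alkylation of the phenoxide; no stereocentres.

**Step 2**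
Reactants: **3**
Product: **4** 2‑allyl‑4,5‑dimethoxyphenol
Conditions: PhNEt2, 200 °C (sealed tube or µW)
Reagents that add atoms: none
Why: Aromatic Claisen [3,3] rearrangement moves the allyl group to the less hindered ortho carbon, which becomes the later quaternary C3a.

**Step 3**
Reactants: **5** 5‑iodo‑1,2,3‑trimethoxybenzene; **6** propyne
Product: **7** 1‑(3,4,5‑trimethoxyphenyl)prop‑1‑yne
Conditions: Pd(PPh3)2Cl2 (3 mol%), CuI (5 mol%), Et3N/THF, rt, propyne (1 atm)
Reagents that add atoms: propyne, CC#C (numbered as **6**)
Why: Sonogashira coupling of an aryl iodide with a terminal alkyne.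

**Step 4 (key step)**
Reactants: **4**; **7** (3 equiv)
Product: **8** (3aS)‑3a‑allyl‑5‑methoxy‑3‑methyl‑2‑(3,4,5‑trimethoxyphenyl)benzofuran‑6(3aH)‑one
Conditions: chiral spirobiindane aryl iodide (10 mol%), mCPBA (1.3 equiv), HFIP/CH2Cl2 1:1, –20 °C; then aq. NaHCO3 workup
Reagents that add atoms: none (the oxidant leaves no atoms in the product, and the C6 methyl is lost as MeOH or Me–X)
Why: Iodane(III) oxidation of the phenol gives an iodane‑bound phenoxonium whose ortho carbon bearing the allyl group is electrophilic; the arylalkyne attacks it through its methyl‑bearing carbon, which sets the quaternary C3a face under catalyst control.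
Proposed new method: The α‑aryl vinyl cation formed is captured by the former phenol oxygen to close the dihydrofuran, and the resulting oxocarbenium delocalised onto the C6‑OMe loses its methyl group on workup to give the C6 ketone. The closest known reactions are the oxidative [3+2] of phenols with styrenes and enantioselective chiral‑iodane phenol dearomatizations.

**Step 5**
Reactants: **8**
Product: **9** (2R,3S,3aR)‑3a‑allyl‑5‑methoxy‑3‑methyl‑2‑(3,4,5‑trimethoxyphenyl)‑3,3a‑dihydrobenzofuran‑6(2H)‑one
Conditions: Et3SiH (5 equiv), TFA (10 equiv), CH2Cl2, –20 → 0 °C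
Reagents that add atoms: none (only H is added)
Why: Ionic hydrogenation of the 2‑aryl enol ether: C3 is protonated from the face anti to the pseudo‑axial allyl group, which puts the methyl syn to the allyl. The aryl‑stabilised oxocarbenium at C2 is then reduced by Et3SiH from the face anti to both the methyl and the allyl. This sets C3 and C2 all‑cis to C3a and leaves the allyl and the dienone untouched. (The CIP label at C3a changes from S to R only because substituent priorities change; the spatial arrangement is unchanged.)

**Step 6**
Reactants: **9**
Product: **10** (2R,3S,3aS,5R)‑3a‑allyl‑5‑methoxy‑3‑methyl‑2‑(3,4,5‑trimethoxyphenyl)‑3,3a,4,5‑tetrahydrobenzofuran‑6(2H)‑one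
Conditions: [(Ph3P)CuH]6 (0.35 equiv), toluene, –20 °C; then sat. aq. NH4Cl
Reagents that add atoms: none (only H is added)
Why: Stryker Cu–H conjugate reduction hits only the more electrophilic α‑methoxyenone C4=C5, because the vinylogous ester and the isolated allyl alkene are inert to it. C5 is set by kinetic protonation of the copper enolate from the face anti to the allyl group, which leaves OMe cis to the allyl group as in the target.

## Self‑check
- Target SMILES: the structure has a cyclohexenone fused to a tetrahydrofuran, the vinylogous ester O–C7a=C7–C6=O, 3a‑allyl, 5‑OMe, 3‑Me and 2‑(3,4,5‑trimethoxyphenyl). In the target, 2‑Ar, 3‑Me and 3a‑allyl are all cis on the five‑ring, and 5‑OMe is cis to the allyl on the six‑ring. The route gives this.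
- Atom balance for Step 4: 4 (C11H14O6… i.e. C11H14O3) + 7 (C12H14O3) gives 8 (C22H24O6) plus CH4 and two electrons removed by the oxidant. Step 5 adds H2 to give 9 (C22H26O6). Step 6 adds H2 to give 10 (C22H28O6).
- Functional group survival: the allyl alkene survives Et3SiH/TFA and Cu–H. The aryl methyl ethers survive all conditions. C5 is set in the last step and nothing follows it.
- Stereocentres: C3a is set in Step 4, C3 and C2 in Step 5, and C5 in Step 6. None is touched afterwards.

## Compound list
1 | 3,4‑dimethoxyphenol | COc1ccc(O)cc1OC | starting material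
2 | allyl bromide | C=CCBr | starting material
3 | 1‑(allyloxy)‑3,4‑dimethoxybenzene | C=CCOc1ccc(OC)c(OC)c1 | intermediate
4 | 2‑allyl‑4,5‑dimethoxyphenol | C=CCc1cc(OC)c(OC)cc1O | intermediate
5 | 5‑iodo‑1,2,3‑trimethoxybenzene | COc1cc(I)cc(OC)c1OC | starting material
6 | propyne | CC#C | starting material
7 | 1‑(3,4,5‑trimethoxyphenyl)propyne | COc1cc(C#CC)cc(OC)c1OC | intermediate
8 | (3aS)‑dienone benzofuranone | C=CC[C@@]12C=C(OC)C(=O)C=C1OC(c1cc(OC)c(OC)c(OC)c1)=C2C | intermediate
9 | (2R,3S,3aR)‑dihydrobenzofuranone dienone | C=CC[C@@]12C=C(OC)C(=O)C=C1O[C@@H](c1cc(OC)c(OC)c(OC)c1)[C@H]2C | intermediate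
10 | (2R,3S,3aS,5R)‑3a‑allyl‑5‑methoxy‑3‑methyl‑2‑(3,4,5‑trimethoxyphenyl)‑3,3a,4,5‑tetrahydrobenzofuran‑6(2H)‑one | C=CC[C@@]12C[C@@H](OC)C(=O)C=C1O[C@@H](c1cc(OC)c(OC)c(OC)c1)[C@H]2C | target

**Total steps:** 6. **Longest linear sequence:** 5 (1 → 3 → 4 → 8 → 9 → 10, counting Steps 1, 2, 4, 5, 6; Step 3 is a parallel branch).

## Three steps most likely to fail
1. **Step 4 (alkyne [3+2] dearomatization and enantioselection).** The vinyl‑cation closure could fail, or the ee could be low.
   Fallback: oxidise **4** with PIDA/MeOH to the isolated quinone monoketal, then run a chiral Brønsted or Lewis acid‑catalysed [3+2] with **7**. If the ee is still low, resolve racemic **8** by preparative chiral HPLC.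
2. **Step 5 (ionic hydrogenation).** Possible problems are low facial selectivity, hydride attack on the protonated vinylogous ester, or acid‑induced dienone–phenol rearrangement.
   Fallback: change the approach by replacing **7** in Step 4 with (Z)‑1‑(3,4,5‑trimethoxyphenyl)propene. This gives the 2,3‑cis dihydrofuran directly through fast capture of the benzylic cation, and Step 5 is dropped.
3. **Step 6 (C5 configuration and chemoselectivity).** The kinetic protonation may give the wrong C5 epimer, or the Cu–H reagent may attack the vinylogous ester.
   Fallback: use the 5‑desmethoxy analogue made from 2‑allyl‑5‑methoxyphenol through Steps 4–5, reduce nothing further, then install C5‑OMe by LDA/Davis oxaziridine α′‑hydroxylation and O‑methylation (MeI, Ag2O). Any wrong C5 epimer is equilibrated under mild base.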